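**Retrosynthetic overview**

1. Numbering: ring A is C1=C2–C3(O-acyl)–C4(CH3)–C5(CH3)–C10 and ring B is C5–C6=C7(OH)–C8(=O)–C9=C10. The strategy rests on the C2–C3 bond of ring A: C2 is the δ-terminus of the C8-centred dienone and C3 the carbinol carbon, both electrophilic by nature, so the bond is made with reversed polarity at C2 (alkenyllithium) and C3 at the acyl level.
2. Late disconnections: the C3 ester (Yamaguchi) to alcohol 22 and acid 36; the diosphenol from the C8 ketone by C7 hydroxylation and oxidation; the C8 ketone by allylic oxidation; the C3 carbinol by reduction of the ring A dienone.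
3. Key disconnection: ring B is present from the start (3-methylcyclohexenone); ring A is formed second by C2–C3 closure of the (Z)-iodovinyl Weinreb amide 15.
4. C4 and C5 come from an Ireland–Claisen rearrangement of the propanoate of (R)-2-iodo-3-methylcyclohex-2-enol; the ring iodide is extended to the (Z)-iodovinyl group by Sonogashira coupling, iododesilylation and diimide reduction.
5. Side chain: Evans hydroxymethylation of a butanoyl oxazolidinone, then Horner–Wadsworth–Emmons olefination with triethyl 4-phosphonocrotonate.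

Key step: step 9

Remarks: β denotes the face of the bicycle that carries the C5 methyl. Building blocks are numbered; reagents are named on the Conditions and reagent lines. The C7 configuration of ketol 40 is left open because step 23 removes it.

**Route**

Step 1
Reactants: 1 3-methylcyclohex-2-en-1-one
Product: 2 2-iodo-3-methylcyclohex-2-en-1-one
Conditions: I2, pyridine, CH2Cl2, rt
Reagents that add atoms: iodine, II
Why: α-Iodination of an enone by the pyridine-mediated addition–iodination–elimination sequence (Johnson procedure), in which the β-methyl group only slows the conjugate addition of pyridine.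

Step 2
Reactants: 2 2-iodo-3-methylcyclohex-2-en-1-one
Product: 3 (R)-2-iodo-3-methylcyclohex-2-en-1-ol
Conditions: (S)-Me-CBS oxazaborolidine [(S)-1-methyl-3,3-diphenyl-tetrahydro-1H,3H-pyrrolo[1,2-c][1,3,2]oxazaborole] (cat.), BH3·SMe2, THF, −20 °C; MeOH
Reagents that add atoms: none
Why: Corey–Bakshi–Shibata reduction in which the iodo-substituted alkenyl arm acts as the large group, so that the (S)-catalyst should deliver hydride to the face giving the (R)-carbinol, the centre that later transmits its chirality to C5.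

Step 3
Reactants: 3 (R)-2-iodo-3-methylcyclohex-2-en-1-ol; 4 propanoyl chloride
Product: 5 (R)-2-iodo-3-methylcyclohex-2-en-1-yl propanoate
Conditions: pyridine, 4-(dimethylamino)pyridine (cat.), CH2Cl2, 0 °C
Reagents that add atoms: none
Why: Acylation of a secondary allylic alcohol with an acid chloride under nucleophilic catalysis; the carbinol centre is not touched.

Step 4
Reactants: 5 (R)-2-iodo-3-methylcyclohex-2-en-1-yl propanoate
Product: 9 (2R)-2-[(1R)-2-iodo-1-methylcyclohex-2-en-1-yl]propanoic acid, via lithium enolate 6 (not isolated), via silyl ketene acetal 7 (not isolated), via trimethylsilyl ester 8 (not isolated)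
Conditions: LiN(i-Pr)2, THF, −78 °C; Me3SiCl, Et3N, −78 °C → rt, then 60 °C; 1 M HCl
Reagents that add atoms: lithium diisopropylamide, CC(C)N([Li])C(C)C (lithium stays in 6 only); chlorotrimethylsilane, C[Si](C)(C)Cl (silicon stays in 7 and 8 only)
Why: Ireland–Claisen rearrangement: kinetic deprotonation in THF without a polar cosolvent should give the enolate with methyl trans to the oxygen–metal bond and hence the (E)-silyl ketene acetal 7, whose [3,3] shift takes place on the ring face of the departing C9–O bond (this fixes the quaternary C5) and is expected to pass through the chair arrangement, because the boat would eclipse the C10 iodine with the silyloxy group, so that the enolate geometry fixes C4 with its methyl on the side that becomes cis to the C5 methyl in ring A.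

Step 5
Reactants: 9 (2R)-2-[(1R)-2-iodo-1-methylcyclohex-2-en-1-yl]propanoic acid
Product: 11 (2R)-2-[(1R)-2-iodo-1-methylcyclohex-2-en-1-yl]-N-methoxy-N-methylpropanamide, via acid chloride 10 (not isolated)
Conditions: (COCl)2, DMF (cat.), CH2Cl2, 0 °C → rt; then MeNHOMe·HCl, pyridine, CH2Cl2, 0 °C
Reagents that add atoms: N,O-dimethylhydroxylamine hydrochloride, CNOC.Cl; oxalyl chloride, O=C(Cl)C(=O)Cl (chlorine stays in 10 only)
Why: Weinreb amide synthesis through the acid chloride, chosen because the neopentyl-type acid is hindered; the short exposure of 10 to pyridine at low temperature should not epimerise C4.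

Step 6
Reactants: 11 (2R)-2-[(1R)-2-iodo-1-methylcyclohex-2-en-1-yl]-N-methoxy-N-methylpropanamide; 12 ethynyltrimethylsilane
Product: 13 (2R)-N-methoxy-N-methyl-2-[(1R)-1-methyl-2-[(trimethylsilyl)ethynyl]cyclohex-2-en-1-yl]propanamide
Conditions: PdCl2(PPh3)2 (cat.), CuI (cat.), i-Pr2NH, THF, rt → 45 °C
Reagents that add atoms: none
Why: Sonogashira coupling of an alkenyl iodide with a terminal alkyne; the tertiary amide and both stereocentres are inert.

Step 7
Reactants: 13 (2R)-N-methoxy-N-methyl-2-[(1R)-1-methyl-2-[(trimethylsilyl)ethynyl]cyclohex-2-en-1-yl]propanamide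
Product: 14 (2R)-2-[(1R)-2-(iodoethynyl)-1-methylcyclohex-2-en-1-yl]-N-methoxy-N-methylpropanamide
Conditions: N-iodosuccinimide, AgNO3 (cat.), acetone, rt, dark
Reagents that add atoms: N-iodosuccinimide, O=C1CCC(=O)N1I
Why: Silver-catalysed iododesilylation of a trimethylsilylalkyne, which passes through the silver acetylide and leaves the ring alkene alone.

Step 8
Reactants: 14 (2R)-2-[(1R)-2-(iodoethynyl)-1-methylcyclohex-2-en-1-yl]-N-methoxy-N-methylpropanamide
Product: 15 (2R)-2-[(1R)-2-[(Z)-2-iodoethenyl]-1-methylcyclohex-2-en-1-yl]-N-methoxy-N-methylpropanamide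
Conditions: 2-nitrobenzenesulfonylhydrazide, Et3N, THF/i-PrOH, rt
Reagents that add atoms: none
Why: Diimide reduction (syn transfer of two hydrogens from HN=NH generated from the sulfonylhydrazide) converts the 1-iodoalkyne into the (Z)-1-iodoalkene without hydrogenolysis of the C–I bond, the trisubstituted ring alkene being much less reactive.

Step 9
Reactants: 15 (2R)-2-[(1R)-2-[(Z)-2-iodoethenyl]-1-methylcyclohex-2-en-1-yl]-N-methoxy-N-methylpropanamide
Product: 18 (1R,8aR)-1,8a-dimethyl-6,7,8,8a-tetrahydronaphthalen-2(1H)-one (4β,5β-dimethyl-1,9-dien-3-one), via dienyllithium 16 (not isolated), via lithium hemiaminal alkoxide 17 (not isolated)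
Conditions: t-BuLi (2.1 equiv), THF, −100 → −78 °C; AcOH/THF, −78 °C
Reagents that add atoms: tert-butyllithium, [Li]C(C)(C)C (lithium stays in 16 and 17 only)
Why: Iodine–lithium exchange at the C2–I bond (first equivalent of t-BuLi; the second destroys the tert-butyl iodide) gives the (Z)-dienyllithium 16, whose carbanion at C2 adds to the Weinreb carbonyl C3 and so forms the C2–C3 bond. The closest known reaction type is the Parham cyclisation, halogen–lithium exchange followed by intramolecular acylation with an N-methoxy-N-methylamide. Ring A closes in the 6-exo-trig mode, the cis relation of C10 and lithium on C1=C2 holding C2 within reach of C3. The five-membered lithium chelate 17 survives until the cold acidic quench, so the ketone never meets an organolithium and a second addition is excluded. No stereocentre is formed: C4 and C5 come unchanged from step 4, and the weakly acidic quench avoids enolisation of 18 towards C4. The step needs chemoselectivity (exchange before attack of t-BuLi on the amide or abstraction of C4–H) and retention of the Z geometry; the fast exchange at −100 °C, the shielding of C4–H by the neighbouring quaternary C5 and the configurational stability of alkenyllithiums at this temperature secure both.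

Step 10
Reactants: 18 (1R,8aR)-1,8a-dimethyl-6,7,8,8a-tetrahydronaphthalen-2(1H)-one
Product: 19 (1R,2S,8aR)-1,8a-dimethyl-1,2,6,7,8,8a-hexahydronaphthalen-2-ol (3β-ol)
Conditions: NaBH4, CeCl3·7H2O, MeOH, −78 °C
Reagents that add atoms: none
Why: Luche reduction (1,2-selective hydride addition to the dienone); the pseudo-axial C5 methyl shields the β face of C3, so hydride should enter from the α face and set the 3β (3S) carbinol cis to both methyls.

Step 11
Reactants: 19 (1R,2S,8aR)-1,8a-dimethyl-1,2,6,7,8,8a-hexahydronaphthalen-2-ol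
Product: 20 3β-(tert-butyldimethylsilyloxy)-4β,5β-dimethyl-1,9-diene (silyl ether of 19)
Conditions: t-BuMe2SiOTf, 2,6-lutidine, CH2Cl2, −78 °C
Reagents that add atoms: tert-butyldimethylsilyl trifluoromethanesulfonate, CC(C)(C)[Si](C)(C)OS(=O)(=O)C(F)(F)F
Why: Silylation of a hindered secondary alcohol with the silyl triflate and a non-nucleophilic base at low temperature, conditions under which the dienylic carbinol should not ionise.

Step 12
Reactants: 20 3β-(tert-butyldimethylsilyloxy)-4β,5β-dimethyl-1,9-diene
Product: 21 (4aR,5R,6S)-6-(tert-butyldimethylsilyloxy)-4a,5-dimethyl-4,4a,5,6-tetrahydronaphthalen-2(3H)-one (3β-silyloxy-1,9-dien-8-one)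
Conditions: CrO3, 3,5-dimethylpyrazole, CH2Cl2, −20 °C
Reagents that add atoms: chromium trioxide, O=[Cr](=O)=O
Why: Allylic oxidation with the CrO3·3,5-dimethylpyrazole complex: C8 is the only allylic methylene and its pseudo-axial hydrogen overlaps with the diene, whereas the C3 hydrogen is pseudo-equatorial and buried under the silyl ether, and oxygenation at C8 gives the linearly conjugated 1,9-dien-8-one.

Step 13
Reactants: 21 (4aR,5R,6S)-6-(tert-butyldimethylsilyloxy)-4a,5-dimethyl-4,4a,5,6-tetrahydronaphthalen-2(3H)-one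
Product: 22 (4aR,5R,6S)-6-hydroxy-4a,5-dimethyl-4,4a,5,6-tetrahydronaphthalen-2(3H)-one (3β-hydroxy-1,9-dien-8-one)
Conditions: HF·pyridine, pyridine, THF, 0 °C → rt
Reagents that add atoms: none
Why: Fluoride-mediated cleavage of the silyl ether under buffered, non-basic conditions, which spares the enolisable dienone and the C4 centre.

Step 14
Reactants: 23 (R)-4-benzyl-1,3-oxazolidin-2-one; 24 butanoyl chloride
Product: 26 (R)-4-benzyl-3-butanoyl-1,3-oxazolidin-2-one, via N-lithio oxazolidinone 25 (not isolated)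
Conditions: n-BuLi, THF, −78 °C; then 24, −78 → 0 °C
Reagents that add atoms: n-butyllithium, [Li]CCCC (lithium stays in 25 only)
Why: N-Acylation of the lithiated Evans oxazolidinone with an acid chloride.

Step 15
Reactants: 26 (R)-4-benzyl-3-butanoyl-1,3-oxazolidin-2-one; 27 1,3,5-trioxane
Product: 29 (4R)-4-benzyl-3-[(2S)-2-(hydroxymethyl)butanoyl]-1,3-oxazolidin-2-one, via chlorotitanium (Z)-enolate 28 (not isolated)
Conditions: TiCl4, i-Pr2NEt, CH2Cl2, 0 °C; then 1,3,5-trioxane, TiCl4, 0 °C
Reagents that add atoms: titanium tetrachloride, Cl[Ti](Cl)(Cl)Cl (titanium and chlorine stay in 28 only)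
Why: Evans hydroxymethylation: the chelated (Z)-chlorotitanium enolate 28 is attacked by the titanium-activated formaldehyde equivalent on the face opposite the benzyl group, which sets the (2S) centre that becomes C6 of the side chain.

Step 16
Reactants: 29 (4R)-4-benzyl-3-[(2S)-2-(hydroxymethyl)butanoyl]-1,3-oxazolidin-2-one
Product: 30 (4R)-4-benzyl-3-[(2S)-2-{[(tert-butyldimethylsilyl)oxy]methyl}butanoyl]-1,3-oxazolidin-2-one
Conditions: t-BuMe2SiCl, imidazole, DMF, rt
Reagents that add atoms: tert-butyldimethylsilyl chloride, CC(C)(C)[Si](C)(C)Cl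
Why: Silylation of a primary alcohol; imidazole is too weak a base to epimerise the α centre or trigger retro-aldol cleavage.

Step 17
Reactants: 30 (4R)-4-benzyl-3-[(2S)-2-{[(tert-butyldimethylsilyl)oxy]methyl}butanoyl]-1,3-oxazolidin-2-one
Product: 31 (2R)-2-{[(tert-butyldimethylsilyl)oxy]methyl}butan-1-ol
Conditions: LiBH4, MeOH, Et2O, 0 °C
Reagents that add atoms: none
Why: Reductive cleavage of the N-acyl oxazolidinone with lithium borohydride, which releases the primary alcohol without touching the α stereocentre and returns the auxiliary.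

Step 18
Reactants: 31 (2R)-2-{[(tert-butyldimethylsilyl)oxy]methyl}butan-1-ol
Product: 32 (2S)-2-{[(tert-butyldimethylsilyl)oxy]methyl}butanal
Conditions: Dess–Martin periodinane, NaHCO3, CH2Cl2, 0 °C → rt
Reagents that add atoms: none
Why: Dess–Martin oxidation of a primary alcohol to the aldehyde under buffered conditions, which keeps the α stereocentre from epimerising.

Step 19
Reactants: 32 (2S)-2-{[(tert-butyldimethylsilyl)oxy]methyl}butanal; 33 triethyl 4-phosphonocrotonate
Product: 35 ethyl (2E,4E,6R)-6-{[(tert-butyldimethylsilyl)oxy]methyl}octa-2,4-dienoate, via lithiated phosphonate 34 (not isolated)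
Conditions: LiN(SiMe3)2, THF, −78 °C; then 32, −78 → 0 °C
Reagents that add atoms: lithium bis(trimethylsilyl)amide, [Li]N([Si](C)(C)C)[Si](C)(C)C (lithium stays in 34 only)
Why: Vinylogous Horner–Wadsworth–Emmons olefination with the γ-lithiated phosphonocrotonate, which is E-selective at the new C4=C5 bond and retains the (E) C2=C3 bond; the weakly basic phosphonate anion at low temperature should not epimerise the aldehyde.

Step 20
Reactants: 35 ethyl (2E,4E,6R)-6-{[(tert-butyldimethylsilyl)oxy]methyl}octa-2,4-dienoate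
Product: 36 (2E,4E,6R)-6-{[(tert-butyldimethylsilyl)oxy]methyl}octa-2,4-dienoic acid
Conditions: LiOH, THF/MeOH/H2O, rt; dilute HCl to pH 4, 0 °C
Reagents that add atoms: lithium hydroxide, [Li+].[OH-]
Why: Saponification of the ethyl ester; the primary silyl ether and the diene acid survive aqueous hydroxide at room temperature.

Step 21
Reactants: 36 (2E,4E,6R)-6-{[(tert-butyldimethylsilyl)oxy]methyl}octa-2,4-dienoic acid; 22 (4aR,5R,6S)-6-hydroxy-4a,5-dimethyl-4,4a,5,6-tetrahydronaphthalen-2(3H)-one
Product: 38 3β-[(2E,4E,6R)-6-{[(tert-butyldimethylsilyl)oxy]methyl}octa-2,4-dienoyloxy]-4β,5β-dimethyl-1,9-dien-8-one, via mixed anhydride 37 (not isolated)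
Conditions: 2,4,6-trichlorobenzoyl chloride, Et3N, THF, rt; then 22, 4-(dimethylamino)pyridine, toluene, rt
Reagents that add atoms: 2,4,6-trichlorobenzoyl chloride, O=C(Cl)c1c(Cl)cc(Cl)cc1Cl (stays in 37 only)
Why: Yamaguchi esterification: the mixed anhydride 37 acylates the hindered pseudo-axial C3 hydroxyl under 4-(dimethylamino)pyridine catalysis with retention at C3, and the ketone and the diene geometry are not affected.

Step 22
Reactants: 38 3β-[(2E,4E,6R)-6-{[(tert-butyldimethylsilyl)oxy]methyl}octa-2,4-dienoyloxy]-4β,5β-dimethyl-1,9-dien-8-one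
Product: 40 7-hydroxy derivative of 38 (α-ketol; C7 epimers), via potassium enolate 39 (not isolated)
Conditions: KN(SiMe3)2, THF, −78 °C; 2-(phenylsulfonyl)-3-phenyloxaziridine, −78 °C; AcOH
Reagents that add atoms: 2-(phenylsulfonyl)-3-phenyloxaziridine, O=S(=O)(c1ccccc1)N1OC1c1ccccc1; potassium bis(trimethylsilyl)amide, [K]N([Si](C)(C)C)[Si](C)(C)C (potassium stays in 39 only)
Why: α-Hydroxylation of a ketone enolate with a Davis oxaziridine: the amide base removes a C7 proton (the only α-hydrogens of the C8 ketone and far more acidic than any C–H of the ester), and the configuration of the new C7 carbinol is irrelevant because it is removed in step 23.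

Step 23
Reactants: 40 7-hydroxy derivative of 38
Product: 42 O-tert-butyldimethylsilyl septeremophilane E (diosphenol with the side-chain silyl ether), via 7,8-diketone 41 (not isolated)
Conditions: Dess–Martin periodinane, NaHCO3, CH2Cl2, rt
Reagents that add atoms: none
Why: Dess–Martin oxidation of the α-ketol to the 7,8-diketone 41, which enolises towards C6 (C5 is quaternary) to the conjugated, hydrogen-bonded diosphenol.

Step 24
Reactants: 42 O-tert-butyldimethylsilyl septeremophilane E
Product: 43 septeremophilane E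
Conditions: HF·pyridine, pyridine, THF, 0 °C → rt
Reagents that add atoms: none
Why: Desilylation of the primary silyl ether with buffered hydrogen fluoride, which tolerates the dienoate ester, the allylic C3–O bond and the diosphenol.

**Compound list**

1 | 3-methylcyclohex-2-en-1-one | CC1=CC(=O)CCC1 | starting material
2 | 2-iodo-3-methylcyclohex-2-en-1-one | CC1=C(I)C(=O)CCC1 | intermediate
3 | (R)-2-iodo-3-methylcyclohex-2-en-1-ol | O[C@@H]1CCCC(C)=C1I | intermediate
4 | propanoyl chloride | CCC(=O)Cl | starting material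
5 | (R)-2-iodo-3-methylcyclohex-2-en-1-yl propanoate | CCC(=O)O[C@@H]1CCCC(C)=C1I | intermediate
6 | lithium enolate of 5 (methyl trans to O–Li) | C/C=C(/O[Li])O[C@@H]1CCCC(C)=C1I | intermediate
7 | (E)-trimethylsilyl ketene acetal of 5 | C/C=C(/O[Si](C)(C)C)O[C@@H]1CCCC(C)=C1I | intermediate
8 | trimethylsilyl (2R)-2-[(1R)-2-iodo-1-methylcyclohex-2-en-1-yl]propanoate | C[Si](C)(C)OC(=O)[C@H](C)[C@@]1(C)CCCC=C1I | intermediate
9 | (2R)-2-[(1R)-2-iodo-1-methylcyclohex-2-en-1-yl]propanoic acid | OC(=O)[C@H](C)[C@@]1(C)CCCC=C1I | intermediate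
10 | (2R)-2-[(1R)-2-iodo-1-methylcyclohex-2-en-1-yl]propanoyl chloride | ClC(=O)[C@H](C)[C@@]1(C)CCCC=C1I | intermediate
11 | (2R)-2-[(1R)-2-iodo-1-methylcyclohex-2-en-1-yl]-N-methoxy-N-methylpropanamide | CON(C)C(=O)[C@H](C)[C@@]1(C)CCCC=C1I | intermediate
12 | ethynyltrimethylsilane | C#C[Si](C)(C)C | starting material
13 | (2R)-N-methoxy-N-methyl-2-[(1R)-1-methyl-2-[(trimethylsilyl)ethynyl]cyclohex-2-en-1-yl]propanamide | CON(C)C(=O)[C@H](C)[C@@]1(C)CCCC=C1C#C[Si](C)(C)C | intermediate
14 | (2R)-2-[(1R)-2-(iodoethynyl)-1-methylcyclohex-2-en-1-yl]-N-methoxy-N-methylpropanamide | CON(C)C(=O)[C@H](C)[C@@]1(C)CCCC=C1C#CI | intermediate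
15 | (2R)-2-[(1R)-2-[(Z)-2-iodoethenyl]-1-methylcyclohex-2-en-1-yl]-N-methoxy-N-methylpropanamide | CON(C)C(=O)[C@H](C)[C@@]1(C)CCCC=C1/C=C\I | intermediate
16 | (Z)-dienyllithium from 15 | CON(C)C(=O)[C@H](C)[C@@]1(C)CCCC=C1/C=C\[Li] | intermediate
17 | lithium alkoxide of the ring A N-methoxy-N-methyl hemiaminal (C3 configuration open) | CON(C)C1(O[Li])C=CC2=CCCC[C@]2(C)[C@H]1C | intermediate
18 | (1R,8aR)-1,8a-dimethyl-6,7,8,8a-tetrahydronaphthalen-2(1H)-one | O=C1C=CC2=CCCC[C@]2(C)[C@H]1C | intermediate
19 | (1R,2S,8aR)-1,8a-dimethyl-1,2,6,7,8,8a-hexahydronaphthalen-2-ol | O[C@H]1C=CC2=CCCC[C@]2(C)[C@H]1C | intermediate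
20 | tert-butyldimethylsilyl ether of 19 | CC(C)(C)[Si](C)(C)O[C@H]1C=CC2=CCCC[C@]2(C)[C@H]1C | intermediate
21 | (4aR,5R,6S)-6-(tert-butyldimethylsilyloxy)-4a,5-dimethyl-4,4a,5,6-tetrahydronaphthalen-2(3H)-one | CC(C)(C)[Si](C)(C)O[C@H]1C=CC2=CC(=O)CC[C@]2(C)[C@H]1C | intermediate
22 | (4aR,5R,6S)-6-hydroxy-4a,5-dimethyl-4,4a,5,6-tetrahydronaphthalen-2(3H)-one | O[C@H]1C=CC2=CC(=O)CC[C@]2(C)[C@H]1C | intermediate
23 | (R)-4-benzyl-1,3-oxazolidin-2-one | O=C1N[C@H](Cc2ccccc2)CO1 | starting material
24 | butanoyl chloride | CCCC(=O)Cl | starting material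
25 | N-lithio derivative of 23 | [Li]N1[C@H](Cc2ccccc2)COC1=O | intermediate
26 | (R)-4-benzyl-3-butanoyl-1,3-oxazolidin-2-one | CCCC(=O)N1[C@H](Cc2ccccc2)COC1=O | intermediate
27 | 1,3,5-trioxane | C1OCOCO1 | starting material
28 | chlorotitanium (Z)-enolate of 26 | CC/C=C(\O[Ti](Cl)(Cl)Cl)N1[C@H](Cc2ccccc2)COC1=O | intermediate
29 | (4R)-4-benzyl-3-[(2S)-2-(hydroxymethyl)butanoyl]-1,3-oxazolidin-2-one | CC[C@@H](CO)C(=O)N1[C@H](Cc2ccccc2)COC1=O | intermediate
30 | (4R)-4-benzyl-3-[(2S)-2-{[(tert-butyldimethylsilyl)oxy]methyl}butanoyl]-1,3-oxazolidin-2-one | CC[C@@H](CO[Si](C)(C)C(C)(C)C)C(=O)N1[C@H](Cc2ccccc2)COC1=O | intermediate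
31 | (2R)-2-{[(tert-butyldimethylsilyl)oxy]methyl}butan-1-ol | CC[C@@H](CO[Si](C)(C)C(C)(C)C)CO | intermediate
32 | (2S)-2-{[(tert-butyldimethylsilyl)oxy]methyl}butanal | CC[C@@H](CO[Si](C)(C)C(C)(C)C)C=O | intermediate
33 | triethyl 4-phosphonocrotonate | CCOC(=O)/C=C/CP(=O)(OCC)OCC | starting material
34 | γ-lithio derivative of 33 | CCOC(=O)/C=C/C([Li])P(=O)(OCC)OCC | intermediate
35 | ethyl (2E,4E,6R)-6-{[(tert-butyldimethylsilyl)oxy]methyl}octa-2,4-dienoate | CC[C@H](/C=C/C=C/C(=O)OCC)CO[Si](C)(C)C(C)(C)C | intermediate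
36 | (2E,4E,6R)-6-{[(tert-butyldimethylsilyl)oxy]methyl}octa-2,4-dienoic acid | CC[C@H](/C=C/C=C/C(=O)O)CO[Si](C)(C)C(C)(C)C | intermediate
37 | mixed anhydride of 36 with 2,4,6-trichlorobenzoic acid | CC[C@H](/C=C/C=C/C(=O)OC(=O)c1c(Cl)cc(Cl)cc1Cl)CO[Si](C)(C)C(C)(C)C | intermediate
38 | C3 ester of 22 with 36 (3β-acyloxy-4β,5β-dimethyl-1,9-dien-8-one) | CC[C@H](/C=C/C=C/C(=O)O[C@H]1C=CC2=CC(=O)CC[C@]2(C)[C@H]1C)CO[Si](C)(C)C(C)(C)C | intermediate
39 | potassium C7-enolate of 38 | CC[C@H](/C=C/C=C/C(=O)O[C@H]1C=CC2=CC(O[K])=CC[C@]2(C)[C@H]1C)CO[Si](C)(C)C(C)(C)C | intermediate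
40 | 7-hydroxy derivative of 38 (C7 configuration open) | CC[C@H](/C=C/C=C/C(=O)O[C@H]1C=CC2=CC(=O)C(O)C[C@]2(C)[C@H]1C)CO[Si](C)(C)C(C)(C)C | intermediate
41 | 7,8-diketone from 40 | CC[C@H](/C=C/C=C/C(=O)O[C@H]1C=CC2=CC(=O)C(=O)C[C@]2(C)[C@H]1C)CO[Si](C)(C)C(C)(C)C | intermediate
42 | O-tert-butyldimethylsilyl septeremophilane E | CC[C@H](/C=C/C=C/C(=O)O[C@H]1C=CC2=CC(=O)C(O)=C[C@]2(C)[C@H]1C)CO[Si](C)(C)C(C)(C)C | intermediate
43 | septeremophilane E (3S,4R,5S; side chain 6R) | CC[C@H](/C=C/C=C/C(=O)O[C@H]1C=CC2=CC(=O)C(O)=C[C@]2(C)[C@H]1C)CO | target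

**Step count**

Total step count: 24. Longest linear sequence: 17 steps (steps 1–13 and 21–24); the side-chain branch (steps 14–20) has 7 steps before the coupling.

**Steps most likely to fail**

Step 9 (key step). The risk is that t-BuLi adds to the amide carbonyl in competition with the exchange, or that the alkenyllithium is protonated before it cyclises (proton transfer from C4–H or base-induced fragmentation of the N–OMe group), which would leave the open-chain diene. The fallback sets out from 15 and returns at 18. The amide of 15 is reduced with i-Bu2AlH (THF, −78 °C) to the aldehyde (2R)-2-[(1R)-2-[(Z)-2-iodoethenyl]-1-methylcyclohex-2-en-1-yl]propanal F1. An intramolecular Nozaki–Hiyama–Kishi reaction (CrCl2, NiCl2 cat., DMSO, rt) then joins C2 to C3 without any strong base and should give the ring A allylic alcohol as a mixture of C3 epimers F2. Dess–Martin oxidation of F2 returns to 18 (the 3β component of F2 is 19 itself).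

Step 12. The risk is loss of site selectivity in the allylic oxidation: attack at the C3–H of the silyl ether, oxygen delivery at C2 or C10 of the delocalised intermediate instead of C8, or over-oxidation of the diene. The fallback sets out from 20 and returns at 21. Sensitised photo-oxygenation (O2, tetraphenylporphyrin, hν, CH2Cl2, 0 °C) uses the ene reaction of singlet oxygen at the trisubstituted C9=C10 bond, whose only allylic hydrogens sit on C8, and should give the tertiary 10-hydroperoxy-1,8-diene F3. Reduction with PPh3 gives the bis-allylic tertiary 10-alcohol F4. Pyridinium chlorochromate [C5H5NH][CrO3Cl] (CH2Cl2, rt) then effects the oxidative 1,3-transposition (Babler–Dauben oxidation) through the chromate at C8, the less hindered terminus, and restores the C9=C10 bond in 21.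

Step 4. The risk is erosion or reversal of the C4 configuration, through leakage into the boat transition state or through incomplete control of the enolate geometry; C5 is not at risk, because it follows from the suprafacial shift. The fallback sets out from 5 and returns at 18; it moves the control of C4 from the sigmatropic transition state to a substrate-controlled protonation on the bicycle. If the rearrangement delivers mainly the C4 epimer (2S)-2-[(1R)-2-iodo-1-methylcyclohex-2-en-1-yl]propanoic acid F5, steps 5–9, which do not touch C4, are run unchanged. They lead by way of the acid chloride F6, the Weinreb amide F7, the silyl enyne F8, the iodoalkyne F9, the (Z)-iodide F10, the dienyllithium F11 and the lithium hemiaminal alkoxide F12 to the 4-epi-dienone F13. F13 is deprotonated at C4 (LiN(i-Pr)2, THF, −78 °C) to the cross-conjugated lithium trienolate F14. Kinetic protonation of F14 at −78 °C with a hindered phenol (2,6-di-tert-butyl-4-methylphenol) should take place on the α face, opposite the pseudo-axial C5 methyl, and place the C4 methyl cis to the C5 methyl, which is 18. The cis isomer is probably not the thermodynamically preferred one, so the quench must be irreversible.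

**Further compounds**

F1 | step 9 | (2R)-2-[(1R)-2-[(Z)-2-iodoethenyl]-1-methylcyclohex-2-en-1-yl]propanal | O=C[C@H](C)[C@@]1(C)CCCC=C1/C=C\I
F2 | step 9 | 4β,5β-dimethyl-1,9-dien-3-ol, C3 epimer mixture | OC1C=CC2=CCCC[C@]2(C)[C@H]1C
F3 | step 12 | 3β-(tert-butyldimethylsilyloxy)-10-hydroperoxy-4β,5β-dimethyl-1,8-diene (C10 configuration open) | CC(C)(C)[Si](C)(C)O[C@H]1C=CC2(OO)C=CCC[C@]2(C)[C@H]1C
F4 | step 12 | 3β-(tert-butyldimethylsilyloxy)-4β,5β-dimethyl-1,8-dien-10-ol (C10 configuration open) | CC(C)(C)[Si](C)(C)O[C@H]1C=CC2(O)C=CCC[C@]2(C)[C@H]1C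
F5 | step 4 | (2S)-2-[(1R)-2-iodo-1-methylcyclohex-2-en-1-yl]propanoic acid | OC(=O)[C@@H](C)[C@@]1(C)CCCC=C1I
F6 | step 4 | (2S)-2-[(1R)-2-iodo-1-methylcyclohex-2-en-1-yl]propanoyl chloride | ClC(=O)[C@@H](C)[C@@]1(C)CCCC=C1I
F7 | step 4 | (2S)-2-[(1R)-2-iodo-1-methylcyclohex-2-en-1-yl]-N-methoxy-N-methylpropanamide | CON(C)C(=O)[C@@H](C)[C@@]1(C)CCCC=C1I
F8 | step 4 | (2S)-N-methoxy-N-methyl-2-[(1R)-1-methyl-2-[(trimethylsilyl)ethynyl]cyclohex-2-en-1-yl]propanamide | CON(C)C(=O)[C@@H](C)[C@@]1(C)CCCC=C1C#C[Si](C)(C)C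
F9 | step 4 | (2S)-2-[(1R)-2-(iodoethynyl)-1-methylcyclohex-2-en-1-yl]-N-methoxy-N-methylpropanamide | CON(C)C(=O)[C@@H](C)[C@@]1(C)CCCC=C1C#CI
F10 | step 4 | (2S)-2-[(1R)-2-[(Z)-2-iodoethenyl]-1-methylcyclohex-2-en-1-yl]-N-methoxy-N-methylpropanamide | CON(C)C(=O)[C@@H](C)[C@@]1(C)CCCC=C1/C=C\I
F11 | step 4 | (Z)-dienyllithium from F10 | CON(C)C(=O)[C@@H](C)[C@@]1(C)CCCC=C1/C=C\[Li]
F12 | step 4 | lithium hemiaminal alkoxide from F11 (C3 configuration open) | CON(C)C1(O[Li])C=CC2=CCCC[C@]2(C)[C@@H]1C
F13 | step 4 | 4-epi-18, (1S,8aR)-1,8a-dimethyl-6,7,8,8a-tetrahydronaphthalen-2(1H)-one | O=C1C=CC2=CCCC[C@]2(C)[C@@H]1C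
F14 | step 4 | lithium C3,C4-enolate of F13 and 18 | [Li]OC1=C(C)[C@@]2(C)CCCC=C2C=C1
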